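The pyrrole ring is cut into a three-atom C2–N1–C5 unit and the unsubstituted C3–C4 pair. The first is the azomethine ylide of the imine between docosanal and methyl glycinate, which already carries both ring substituents: C1' of the henicosyl chain on C5 and the future formyl carbon, as an ester, on C2. The second is (E)-1,2-bis(phenylsulfonyl)ethene, an acetylene equivalent. In one telescoped operation the imine is formed, AgOAc and triethylamine trigger the 3+2 cycloaddition, and DBU expels both sulfinates to give the aromatic 2,5-disubstituted pyrrole ester. A cold hydride reduction and a MnO2 oxidation then adjust the ester to the aldehyde.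

Key step: step 2

Remark: the chloride of 3 is filtered off as triethylammonium chloride before AgOAc is added, because it would otherwise remove the catalyst as AgCl; the target has no stereocentre.

Step 1
Reactants: 1 docosan-1-ol
Product: 2 docosanal
Conditions: IBX (2 equiv), EtOAc, 80 °C; filter, concentrate; used at once
Reagents that add atoms: none
Why: IBX oxidation of a primary alcohol (pentavalent iodine) stops at the aldehyde when no water is present, and hot ethyl acetate dissolves the waxy alcohol while the oxidant and its reduced form stay solid and are filtered off.

Step 2
Reactants: 2 docosanal; 3 glycine methyl ester hydrochloride; 4 (E)-1,2-bis(phenylsulfonyl)ethene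
Product: 8 methyl 5-henicosyl-1H-pyrrole-2-carboxylate, via methyl glycinate 5 (not isolated), via aldimine 6 (not isolated), via disulfonyl pyrrolidine 7 (not isolated)
Conditions: 2 and 3 (1:1), Et3N (1 equiv), MgSO4, CH2Cl2, rt; solvent exchange to THF, filter off MgSO4 and Et3N·HCl under N2; 4 (0.9 equiv), AgOAc (10 mol%), Et3N (10 mol%), THF, rt, dark; then DBU (3 equiv), rt to 50 °C
Reagents that add atoms: none
Why: Amine 5, freed by Et3N, condenses with 2 to aldimine 6, whose N,O-chelation to monovalent silver acidifies the glycine CH2 so that Et3N forms the metallated azomethine ylide; this adds across the doubly activated alkene of 4, concertedly or by a Michael–Mannich sequence, making C2–C3 and C4–C5 and giving pyrrolidine 7. DBU then removes H-2 next to the ester with E1cB loss of the C3 sulfinate, the enamine so formed pushes out the C4 sulfinate, and proton loss from C5 leaves the aromatic 1H-pyrrole 8. The closest known chemistry is the silver- or copper-catalysed cycloaddition of aryl aldimines of glycine esters with this disulfone followed by base-induced double loss of sulfinic acid, here applied to an enolisable aliphatic aldimine. The one ring is closed intermolecularly in the 3+2 event itself, the C2–N1–C5 dipole joining both ends of the C3–C4 unit (a 5-endo-trig Mannich closure at C5 if the addition is stepwise). Four stereocentres arise in 7 (2,5-cis from the W-shaped chelated dipole, 3,4-trans from the E alkene) but none needs control because aromatisation erases them all, and the symmetric dipolarophile leaves the dipole alone to fix the 2,5-pattern. The selectivity needed is deprotonation at the glycine carbon in preference to aza-enolisation of the aliphatic aldimine, which the ester, the silver chelate and the weak base Et3N secure, while using 4 as the limiting partner and adding it only after the imine has formed suppresses conjugate addition of N–H groups to it.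

Step 3
Reactants: 8 methyl 5-henicosyl-1H-pyrrole-2-carboxylate
Product: 9 (5-henicosyl-1H-pyrrol-2-yl)methanol
Conditions: LiAlH4 (2.5 equiv), THF, 0 °C to rt; H2O, 15% aq NaOH, H2O at 0 °C; filter, concentrate below 30 °C; crude 9 used at once
Reagents that add atoms: none
Why: This is an ester-to-carbinol reduction by LiAlH4 in which the N–H proton is removed first and hydride then takes the ester to the aluminium alkoxide of the pyrrol-2-ylmethanol, and keeping the mixture at or below room temperature with a basic quench should stop the alkoxide from ionising towards the 2-methylpyrrole or towards oligomers.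

Step 4
Reactants: 9 (5-henicosyl-1H-pyrrol-2-yl)methanol
Product: 10 5-henicosyl-1H-pyrrole-2-carbaldehyde
Conditions: activated MnO2 (15 equiv), CH2Cl2, rt; filter through Celite; chromatography or recrystallisation
Reagents that add atoms: none
Why: MnO2 oxidation of an activated heteroaryl carbinol is fast on the electron-rich pyrrole and stops at the aldehyde, whose conjugation with N1 as a vinylogous formamide should make 10 far more robust than 9.

Compound list
1 | docosan-1-ol | CCCCCCCCCCCCCCCCCCCCCCO | starting material
2 | docosanal | CCCCCCCCCCCCCCCCCCCCCC=O | intermediate
3 | glycine methyl ester hydrochloride | Cl.NCC(=O)OC | starting material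
4 | (E)-1,2-bis(phenylsulfonyl)ethene | O=S(=O)(/C=C/S(=O)(=O)c1ccccc1)c1ccccc1 | starting material
5 | methyl glycinate (free base, formed in the flask, not isolated) | NCC(=O)OC | intermediate
6 | methyl 2-[(E)-docosylideneamino]acetate (not isolated) | CCCCCCCCCCCCCCCCCCCCC/C=N/CC(=O)OC | intermediate
7 | methyl 5-henicosyl-3,4-bis(phenylsulfonyl)pyrrolidine-2-carboxylate (not isolated; racemic diastereomer mixture, 2,5-cis and 3,4-trans expected, the four transient stereocentres left undefined) | CCCCCCCCCCCCCCCCCCCCCC1NC(C(=O)OC)C(S(=O)(=O)c2ccccc2)C1S(=O)(=O)c3ccccc3 | intermediate
8 | methyl 5-henicosyl-1H-pyrrole-2-carboxylate | CCCCCCCCCCCCCCCCCCCCCc1ccc(C(=O)OC)[nH]1 | intermediate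
9 | (5-henicosyl-1H-pyrrol-2-yl)methanol | CCCCCCCCCCCCCCCCCCCCCc1ccc(CO)[nH]1 | intermediate
10 | 5-henicosyl-1H-pyrrole-2-carbaldehyde | CCCCCCCCCCCCCCCCCCCCCc1ccc(C=O)[nH]1 | target

Total step count: 4
Longest linear sequence: 4 steps (1 to 2 to 8 to 9 to 10)

Steps most likely to fail

Step 2. The aliphatic aldimine may tautomerise to its enamine and self-condense, or amine nitrogen may add to the disulfone, faster than the silver ylide is trapped, so that little pyrrolidine forms and the aromatisation has nothing to work on. The fallback builds the same ring by a Paal–Knorr condensation; it sets out from docosanal 2 and comes back at the target 10, passing by 8 and 9. Addition of [2-(1,3-dioxolan-2-yl)ethyl]magnesium bromide in THF at 0 °C should give racemic 1-(1,3-dioxolan-2-yl)tetracosan-3-ol F1. IBX in ethyl acetate at 80 °C should oxidise it to 1-(1,3-dioxolan-2-yl)tetracosan-3-one F2. Heating F2 with NH4OAc in acetic acid should unmask the aldehyde and close the ring to 2-henicosyl-1H-pyrrole F3. Vilsmeier–Haack formylation (POCl3, DMF, 0 °C to rt, then aqueous NaOAc) at the free alpha position should then give 10.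

Step 3. The N-metallated aluminium alkoxide may lose its oxygen to an azafulvene that takes up more hydride, which is over-reduction to the 2-methylpyrrole, or the carbinol may ionise in the same way during work-up and oligomerise. The fallback uses no hydride and no carbinol and trades the ester carbon for a formyl carbon from DMF; it sets out from 8 and comes back at 10. LiOH in THF/MeOH/H2O at 60 °C should give 5-henicosyl-1H-pyrrole-2-carboxylic acid F4. Heating F4 in 2-aminoethanol at about 170 °C should decarboxylate it to 2-henicosyl-1H-pyrrole F3, the compound also met in the fallback to step 2. Vilsmeier–Haack formylation as above should then give 10.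

Step 4. On the oxidant surface or during handling the carbinol may lose water to an azafulvenium ion and self-condense before it is oxidised, and the waxy substrate may stay adsorbed on the large excess of solid. The fallback reaches the aldehyde from the acyl oxidation level by a McFadyen–Stevens reduction, so that 9 is never made; it sets out from 8 and comes back at 10. Hydrazine hydrate in refluxing ethanol should give 5-henicosyl-1H-pyrrole-2-carbohydrazide F5. 4-Toluenesulfonyl chloride in pyridine at 0 °C should sulfonylate the terminal nitrogen to 5-henicosyl-N'-(4-methylphenylsulfonyl)-1H-pyrrole-2-carbohydrazide F6. Na2CO3 in ethylene glycol at 160 °C should then fragment F6, with loss of sulfinate and nitrogen, to 10.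

Further compounds
F1 | step 2 | 1-(1,3-dioxolan-2-yl)tetracosan-3-ol (racemic) | CCCCCCCCCCCCCCCCCCCCCC(O)CCC1OCCO1
F2 | step 2 | 1-(1,3-dioxolan-2-yl)tetracosan-3-one | CCCCCCCCCCCCCCCCCCCCCC(=O)CCC1OCCO1
F3 | step 2 | 2-henicosyl-1H-pyrrole | CCCCCCCCCCCCCCCCCCCCCc1ccc[nH]1
F4 | step 3 | 5-henicosyl-1H-pyrrole-2-carboxylic acid | CCCCCCCCCCCCCCCCCCCCCc1ccc(C(=O)O)[nH]1
F5 | step 4 | 5-henicosyl-1H-pyrrole-2-carbohydrazide | CCCCCCCCCCCCCCCCCCCCCc1ccc(C(=O)NN)[nH]1
F6 | step 4 | 5-henicosyl-N'-(4-methylphenylsulfonyl)-1H-pyrrole-2-carbohydrazide | CCCCCCCCCCCCCCCCCCCCCc1ccc(C(=O)NNS(=O)(=O)c2ccc(C)cc2)[nH]1
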